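The numbers in the tables come from a simulation from invented constants.

Two questions stand over the next flask, its conversion and its target, and one balance ties them together, so the charge can be planned from a single estimate.

| flask | starting material | partner | remark | time |
|---|---|---|---|---|
| summer | 0.24 M | 1.5 equiv | run made earlier |  |
| dawn | 0.54 M | 1.5 equiv | run made earlier |  |
| flask | 0.36 M | 1.50 equiv |  | 1.5 h |

- summer (time / min: starting material / %, target / %): 25.0: 18.8, 10.0; 50.0: 19.6, 10.5; 80.0: 19.9, 9.6; 120: 19.5, 10.8
- dawn (time / min: starting material / %, target / %): 25.0: 21.4, 7.0; 50.0: 21.3, 5.3; 80.0: 22.1, 5.7; 120: 22.2, 6.8

(scatter of a reading: 0.5 percentage points)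

1. share of the starting material used up at 1.5 h
2. target at 1.5 h, in percent of the starting material charged

- the numbers in the tables scatter by 0.5 percentage points (one standard deviation)
- steps that have been proposed: intermediate D -> side product; partner + intermediate A -> intermediate B; intermediate B -> intermediate D; partner + intermediate A -> intermediate C; intermediate C -> intermediate D; starting material + partner -> intermediate A; intermediate A -> target

In the summer and dawn runs the readings stand level from 25.0 min to 120 min, with target averaging 10.2% in the summer run and 6.20% in the dawn run. Each starting material used up takes one partner, and each that does not end as target takes a second. On mean readings, as fractions of the charge: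

summer: 1.51

dawn: 1.50

mean: 1.51

This mean is the partner bill: partner spent per starting material charged, twice the conversion less the target fraction. It matches the 1.5 equiv charged, so partner reads as the limiting reagent. The plan is therefore to leave the time at 1.5 h and vary partner equivalents for conversion and concentration for target.

A power law through the two target means gives, by the reckoning here:

target at 0.36 M: 7.96%

conversion, the sum of bill and target over two: 79.3%

The forecast, slightly apart from this, gives 79.1% and 8.1%, and reads the plateau so: “That looks like the partner running out, not an equilibrium.”

The flask gives 79.1% and 8.22%.

    intermediate D → side product (k = 0.0250 /s)
    partner + intermediate A → intermediate B (k = 0.240 /M/s)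
    intermediate B → intermediate D (k = 0.0120 /s)
    partner + intermediate A → intermediate C (k = 1.40 /M/s)
    intermediate C → intermediate D (k = 0.0260 /s)
    starting material + partner → intermediate A (k = 0.180 /M/s)
    intermediate A → target (k = 0.0170 /s)

In this flask the partner stands at 0% of its charge after 1.50 h, and twice the conversion less the target comes to 1.50. The neighbour charged with 0.380 equiv of partner takes the same reckoning. Its bill, scaled to that charge, is 0.381, and with its target of 10.1% the sum over two gives a conversion of 24.1%. That neighbour's simulated conversion is 24.0%, with partner at 0% of its charge and starting material at 76.0%.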